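The cyclopentane ring is closed last, by bonding C2 (a CH2) to the carbinol carbon C3 (azulene numbering). A SmI2 Barbier cyclisation of a cycloheptenyl isopropyl ketone that carries a 2-iodoethyl arm on the neighbouring quaternary carbon C8a forms this bond, the trans-fused five-membered ring and the tertiary alcohol in one operation. It exploits the oxygen at C4 of the seven-membered ring, cis to the acyl group: an O4–metal–O3 chelate fixes the carbonyl face and writes the syn C3/C4 diol. The precursor is assembled by enantioselective palladium allylation of a butyrolactone (C8a), ring-closing metathesis (seven-membered ring) and copper-catalysed conjugate borylation (C4–O, C3a–H).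

Key step: step 10

Remark: locants C1–C8a are those of the azulene skeleton of the target and are used for the corresponding atoms of all intermediates. The ligand antipode named in step 2 is assigned by analogy with related substrates, not from data on these compounds.

Step 1
Reactants: 1 3-methyloxolan-2-one (racemic α-methyl-γ-butyrolactone); 2 prop-2-en-1-yl carbonochloridate (allyl chloroformate)
Product: 3 prop-2-en-1-yl 3-methyl-2-oxooxolane-3-carboxylate (racemic)
Conditions: LiN(i-Pr)2, THF, −78 °C; then 2, −78 → 0 °C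
Reagents that add atoms: none
Why: Claisen-type C-acylation of the lactone lithium enolate by the chloroformate gives the quaternary allyl β-ester; the stereocentre is racemic here and is erased and reset in step 2.

Step 2
Reactants: 3 prop-2-en-1-yl 3-methyl-2-oxooxolane-3-carboxylate
Product: 4 (3S)-3-methyl-3-(prop-2-en-1-yl)oxolan-2-one
Conditions: Pd2(dba)3 (2.5 mol %), (R)-t-BuPHOX (6 mol %), toluene, 30 °C
Reagents that add atoms: none
Why: Decarboxylative asymmetric allylic alkylation (Tsuji–Trost type): ionisation and loss of CO2 give a palladium-allyl lactone enolate pair, and C–C bond formation inside the chiral P,N-ligand sphere should set the quaternary centre C8a (S in the lactone).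

Step 3
Reactants: 4 (3S)-3-methyl-3-(prop-2-en-1-yl)oxolan-2-one; 5 4-bromo-2-methylbut-1-ene
Product: 7 (6S)-6-(2-hydroxyethyl)-2,6-dimethylnona-1,8-dien-5-one, via (3-methylbut-3-en-1-yl)lithium 6 (not isolated)
Conditions: 5, Li, Et2O, 0 °C; then 4, THF, −78 °C; aq NH4Cl
Reagents that add atoms: lithium, [Li] (lithium of 6 only)
Why: 1,2-Addition of a primary organolithium to the lactone carbonyl: the tetrahedral lithium lactolate is stable at −78 °C, so only one equivalent should add, and the quaternary α-carbon can neither enolise nor epimerise.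

Step 4
Reactants: 7 (6S)-6-(2-hydroxyethyl)-2,6-dimethylnona-1,8-dien-5-one
Product: 8 (6S)-6-(2-chloroethyl)-2,6-dimethylnona-1,8-dien-5-one
Conditions: N-chlorosuccinimide, PPh3, CH2Cl2, 0 → 25 °C
Reagents that add atoms: N-chlorosuccinimide, ClN1C(=O)CCC1=O
Why: Appel-type chlorination: the primary alcohol of the open-chain tautomer (7 equilibrates with its cyclic hemiketal) forms an alkoxyphosphonium salt that chloride displaces by SN2, and a chloride is chosen because it should survive the organolithium chemistry of step 7.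

Step 5
Reactants: 8 (6S)-6-(2-chloroethyl)-2,6-dimethylnona-1,8-dien-5-one
Product: 9 (2S)-2-(2-chloroethyl)-2,5-dimethylcyclohept-4-en-1-one
Conditions: second-generation Grubbs catalyst RuCl2(=CHPh)(H2IMes)(PCy3) (5 mol %), CH2Cl2 (5 mM), 40 °C
Reagents that add atoms: none
Why: Ring-closing metathesis between the allyl and isopropenyl groups should give the trisubstituted cycloheptene with loss of ethene, helped by the gem-disubstituted carbon (Thorpe–Ingold effect); the stereocentre is not involved.

Step 6
Reactants: 9 (2S)-2-(2-chloroethyl)-2,5-dimethylcyclohept-4-en-1-one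
Product: 10 N'-[(2S)-2-(2-chloroethyl)-2,5-dimethylcyclohept-4-en-1-ylidene]-2,4,6-tri(propan-2-yl)benzenesulfonohydrazide (E geometry expected)
Conditions: 2,4,6-(i-Pr)3C6H2SO2NHNH2, HCl (cat.), MeCN–THF, 25 °C
Reagents that add atoms: 2,4,6-tri(propan-2-yl)benzenesulfonohydrazide, CC(C)c1cc(C(C)C)c(S(=O)(=O)NN)c(C(C)C)c1
Why: Acid-catalysed condensation of the ketone with the arylsulfonyl hydrazide gives the hydrazone, with the N–N bond expected anti to the quaternary carbon, the geometry needed for syn-deprotonation at the ring CH2.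

Step 7
Reactants: 10 the hydrazone of step 6; 11 N-methoxy-N,2-dimethylpropanamide
Product: 13 1-[(7S)-7-(2-chloroethyl)-4,7-dimethylcyclohepta-1,4-dien-1-yl]-2-methylpropan-1-one, via alkenyllithium 12 (not isolated)
Conditions: n-BuLi (2.1 equiv), THF, −78 → 0 °C; then 11, −78 → 0 °C; aq NH4Cl
Reagents that add atoms: butyllithium, [Li]CCCC (lithium of 12 only)
Why: Shapiro reaction: the hydrazone dianion loses sulfinate and N2 to give the alkenyllithium regiospecifically (only one α-carbon bears hydrogen), and its acylation by the N-methoxy-N-methylamide stops at the chelated tetrahedral adduct, which should release the enone on work-up.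

Step 8
Reactants: 13 1-[(7S)-7-(2-chloroethyl)-4,7-dimethylcyclohepta-1,4-dien-1-yl]-2-methylpropan-1-one
Product: 15 1-[(1S,2R,7S)-7-(2-chloroethyl)-2-hydroxy-4,7-dimethylcyclohept-4-en-1-yl]-2-methylpropan-1-one, via boryl ketone 14 (not isolated)
Conditions: CuCl (5 mol %), NaOt-Bu (10 mol %), the matched enantiomer of QuinoxP* (6 mol %), B2pin2, MeOH, THF, 25 °C; then H2O2, aq NaHCO3, 0 °C
Reagents that add atoms: bis(pinacolato)diboron, CC1(C)OB(OC1(C)C)B1OC(C)(C)C(C)(C)O1 (boron of 14 only); hydrogen peroxide, OO
Why: Copper-catalysed conjugate borylation followed by C–B oxidation with retention: the Cu–Bpin species should add to the β-carbon C4 on the face anti to the pseudo-axial chloroethyl arm (allylic 1,2-strain with the acyl group puts the larger C8a substituent axial, and the ligand enantiomer is chosen to reinforce this), and methanol should protonate the enolate at C3a anti to the new boryl group, giving the cis β-hydroxy ketone.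

Step 9
Reactants: 15 1-[(1S,2R,7S)-7-(2-chloroethyl)-2-hydroxy-4,7-dimethylcyclohept-4-en-1-yl]-2-methylpropan-1-one
Product: 16 1-[(1S,2R,7S)-2-hydroxy-7-(2-iodoethyl)-4,7-dimethylcyclohept-4-en-1-yl]-2-methylpropan-1-one
Conditions: NaI, 2-butanone, 70 °C
Reagents that add atoms: sodium iodide, [Na+].[I-]
Why: Finkelstein SN2 exchange at the unhindered primary carbon, driven by precipitation of NaCl; the neutral conditions should leave the aldol and its stereocentres intact.

Step 10
Reactants: 16 1-[(1S,2R,7S)-2-hydroxy-7-(2-iodoethyl)-4,7-dimethylcyclohept-4-en-1-yl]-2-methylpropan-1-one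
Product: 18 (3R,3aS,4R,8aR)-6,8a-dimethyl-3-(propan-2-yl)-1,2,3,3a,4,5,8,8a-octahydroazulene-3,4-diol, via lithium alkoxide 17 (not isolated)
Conditions: LiN(SiMe3)2 (1.0 equiv), THF, −78 °C; then SmI2 (2.5 equiv), NiI2 (1 mol %), THF, −78 → −20 °C; aq NH4Cl
Reagents that add atoms: lithium bis(trimethylsilyl)amide, [Li]N([Si](C)(C)C)[Si](C)(C)C (lithium of 17 only)
Why: Samarium Barbier reaction, the closest known type being the chelation-controlled SmI2 cyclisation of ω-iodoalkyl ketones that carry a β-oxygen: two single-electron transfers (relayed by the nickel catalyst) turn the primary C–I bond into a carbon nucleophile on trivalent samarium (R–SmI2), which adds to the isopropyl ketone to form the C2–C3 bond. The five-membered ring closes in the 5-exo-trig mode on the carbonyl carbon. The new stereocentre C3 is controlled by the C4 alkoxide, which with the carbonyl oxygen forms a six-membered metal chelate that holds O3 syn to C4, so that the arm on C8a meets the carbonyl carbon on the one face that leaves the hydroxyl cis to the C4 oxygen and the angular methyl and the isopropyl group on the open face next to H-3a; the steric bias of the axial methyl points the same way. The trans ring fusion is inherited, not made: the arm on C8a and the acyl group on C3a are trans and both pseudo-equatorial, hence gauche and within bonding distance. The step needs C–I reduction to outrun ketone reduction and the carbon nucleophile to add before it is protonated, which the fast reduction of primary iodides, the hindered dialkyl ketone and the prior conversion of the hydroxyl into its alkoxide should secure.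

Step 11
Reactants: 18 (3R,3aS,4R,8aR)-6,8a-dimethyl-3-(propan-2-yl)-1,2,3,3a,4,5,8,8a-octahydroazulene-3,4-diol; 19 4-(acetyloxy)benzoyl chloride
Product: 21 (3R,3aS,4R,8aR)-3-hydroxy-6,8a-dimethyl-3-(propan-2-yl)-1,2,3,3a,4,5,8,8a-octahydroazulen-4-yl 4-hydroxybenzoate, via aryl acetate 20 (not isolated)
Conditions: 19, pyridine, DMAP (0.2 equiv), CH2Cl2, 0 → 25 °C; then pyrrolidine, 25 °C
Reagents that add atoms: none
Why: Nucleophilic acyl substitution at the only acylable (secondary) hydroxyl, the tertiary C3 hydroxyl being inert, followed by aminolysis of the more electrophilic aryl acetate, which should unmask the phenol while the hindered benzoate survives; no stereocentre is touched.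

Compound list
1 | 3-methyloxolan-2-one (racemic) | CC1CCOC1=O | starting material
2 | prop-2-en-1-yl carbonochloridate | C=CCOC(=O)Cl | starting material
3 | prop-2-en-1-yl 3-methyl-2-oxooxolane-3-carboxylate (racemic) | C=CCOC(=O)C1(C)CCOC1=O | intermediate
4 | (3S)-3-methyl-3-(prop-2-en-1-yl)oxolan-2-one | C=CC[C@@]1(C)CCOC1=O | intermediate
5 | 4-bromo-2-methylbut-1-ene | CC(=C)CCBr | starting material
6 | (3-methylbut-3-en-1-yl)lithium (not isolated) | [Li]CCC(C)=C | intermediate
7 | (6S)-6-(2-hydroxyethyl)-2,6-dimethylnona-1,8-dien-5-one | C=CC[C@@](C)(CCO)C(=O)CCC(C)=C | intermediate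
8 | (6S)-6-(2-chloroethyl)-2,6-dimethylnona-1,8-dien-5-one | C=CC[C@@](C)(CCCl)C(=O)CCC(C)=C | intermediate
9 | (2S)-2-(2-chloroethyl)-2,5-dimethylcyclohept-4-en-1-one | CC1=CC[C@@](C)(CCCl)C(=O)CC1 | intermediate
10 | N'-[(2S)-2-(2-chloroethyl)-2,5-dimethylcyclohept-4-en-1-ylidene]-2,4,6-tri(propan-2-yl)benzenesulfonohydrazide | CC1=CC[C@@](C)(CCCl)C(=NNS(=O)(=O)c2c(C(C)C)cc(C(C)C)cc2C(C)C)CC1 | intermediate
11 | N-methoxy-N,2-dimethylpropanamide | CC(C)C(=O)N(C)OC | starting material
12 | [(7S)-7-(2-chloroethyl)-4,7-dimethylcyclohepta-1,4-dien-1-yl]lithium (not isolated) | CC1=CC[C@@](C)(CCCl)C([Li])=CC1 | intermediate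
13 | 1-[(7S)-7-(2-chloroethyl)-4,7-dimethylcyclohepta-1,4-dien-1-yl]-2-methylpropan-1-one | CC1=CC[C@@](C)(CCCl)C(C(=O)C(C)C)=CC1 | intermediate
14 | 1-[(1R,2R,7S)-7-(2-chloroethyl)-4,7-dimethyl-2-(4,4,5,5-tetramethyl-1,3,2-dioxaborolan-2-yl)cyclohept-4-en-1-yl]-2-methylpropan-1-one (not isolated) | CC1=CC[C@@](C)(CCCl)[C@H](C(=O)C(C)C)[C@H](B2OC(C)(C)C(C)(C)O2)C1 | intermediate
15 | 1-[(1S,2R,7S)-7-(2-chloroethyl)-2-hydroxy-4,7-dimethylcyclohept-4-en-1-yl]-2-methylpropan-1-one | CC1=CC[C@@](C)(CCCl)[C@H](C(=O)C(C)C)[C@H](O)C1 | intermediate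
16 | 1-[(1S,2R,7S)-2-hydroxy-7-(2-iodoethyl)-4,7-dimethylcyclohept-4-en-1-yl]-2-methylpropan-1-one | CC1=CC[C@@](C)(CCI)[C@H](C(=O)C(C)C)[C@H](O)C1 | intermediate
17 | lithium alkoxide of 16 (not isolated) | CC1=CC[C@@](C)(CCI)[C@H](C(=O)C(C)C)[C@H](O[Li])C1 | intermediate
18 | (3R,3aS,4R,8aR)-6,8a-dimethyl-3-(propan-2-yl)-1,2,3,3a,4,5,8,8a-octahydroazulene-3,4-diol | CC1=CC[C@@]2(C)CC[C@@](O)(C(C)C)[C@@H]2[C@H](O)C1 | intermediate
19 | 4-(acetyloxy)benzoyl chloride | CC(=O)Oc1ccc(C(=O)Cl)cc1 | starting material
20 | (3R,3aS,4R,8aR)-3-hydroxy-6,8a-dimethyl-3-(propan-2-yl)-1,2,3,3a,4,5,8,8a-octahydroazulen-4-yl 4-(acetyloxy)benzoate (not isolated) | CC1=CC[C@@]2(C)CC[C@@](O)(C(C)C)[C@@H]2[C@H](OC(=O)c2ccc(OC(C)=O)cc2)C1 | intermediate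
21 | (3R,3aS,4R,8aR)-3-hydroxy-6,8a-dimethyl-3-(propan-2-yl)-1,2,3,3a,4,5,8,8a-octahydroazulen-4-yl 4-hydroxybenzoate | CC1=CC[C@@]2(C)CC[C@@](O)(C(C)C)[C@@H]2[C@H](OC(=O)c2ccc(O)cc2)C1 | target

Total step count: 11. Longest linear sequence: 11 steps (1 → 21).

Steps most likely to fail

Step 8. The boron may be delivered to the wrong face of the twisted, hindered enone, or the enolate may be protonated syn to boron, or the aldol may epimerise at C3a during oxidation. Any of these would give the wrong configuration at C4 or C3a. The fallback sets out from 13 and returns at 18; it inverts the order of ring closure and oxygenation so that the bicyclic frame relays the stereochemistry. Finkelstein exchange (NaI, 2-butanone, 70 °C) should give 1-[(7S)-7-(2-iodoethyl)-4,7-dimethylcyclohepta-1,4-dien-1-yl]-2-methylpropan-1-one F1. Iodine–lithium exchange (t-BuLi, 2.1 equiv, Et2O–pentane, −78 °C) then triggers a 5-exo-trig 1,2-addition of the primary alkyllithium to the enone carbonyl. This forms the same C2–C3 bond and gives (3R,8aR)-6,8a-dimethyl-3-(propan-2-yl)-1,2,3,5,8,8a-hexahydroazulen-3-ol F2, with the isopropyl group expected anti to the angular methyl. Hydroxyl-directed epoxidation (VO(acac)2, t-BuOOH, CH2Cl2) should deliver oxygen to the C3a=C4 bond syn to the C3 hydroxyl and leave the remote trisubstituted alkene alone. The product is (3R,3aS,4R,8aR)-3a,4-epoxy-6,8a-dimethyl-3-(propan-2-yl)-1,2,3,3a,4,5,8,8a-octahydroazulen-3-ol F3. Reductive opening with the trivalent titanium reagent Cp2TiCl (from Cp2TiCl2 and Mn, THF, water as hydrogen-atom donor) breaks the C3a–O bond to the tertiary radical. This radical should take up hydrogen on the α face, anti to the two titanium-bound oxygens, to give 18.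

Step 10. The carbon nucleophile may be protonated before it adds (net reduction of C–I to C–H), the lithium aldolate may undergo retro-aldol cleavage, or closure to the trans-fused ring may be slow. The fallback sets out from 16 and returns at 18; it caps the hydroxyl and closes the ring by a polar instead of a single-electron process. Silylation (Et3SiOTf, 2,6-lutidine, CH2Cl2, −78 °C) should give 1-[(1S,2R,7S)-7-(2-iodoethyl)-4,7-dimethyl-2-(triethylsilyloxy)cyclohept-4-en-1-yl]-2-methylpropan-1-one F4. Iodine–lithium exchange (t-BuLi, 2.1 equiv, Et2O–pentane, −78 °C) and 5-exo-trig addition of the alkyllithium to the ketone, now under steric control (isopropyl away from the axial methyl and the silyloxy group), should give (3R,3aS,4R,8aR)-6,8a-dimethyl-3-(propan-2-yl)-4-(triethylsilyloxy)-1,2,3,3a,4,5,8,8a-octahydroazulen-3-ol F5. Desilylation (Bu4NF, THF) returns 18.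

Step 2. Facial discrimination of the small, nearly symmetrical lactone enolate may be insufficient, which would leave the product of low enantiomeric purity. The fallback sets out from 1 and returns at 4; it replaces catalysis by a classical resolution. Direct allylation (LiN(i-Pr)2, allyl bromide, THF, −78 °C) gives racemic 3-methyl-3-(prop-2-en-1-yl)oxolan-2-one F6. Aminolysis with (S)-1-phenylethylamine and AlMe3 (toluene, 60 °C) gives two diastereomeric hydroxy amides. (2S)-2-(2-hydroxyethyl)-2-methyl-N-[(1S)-1-phenylethyl]pent-4-enamide F7 is separated by crystallisation or chromatography from its (2R)-2-(2-hydroxyethyl)-2-methyl-N-[(1S)-1-phenylethyl]pent-4-enamide diastereomer F8. Acid-mediated relactonisation of F7 (aq H2SO4, dioxane, 80 °C) releases the amine and returns 4.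

Further compounds
F1 | step 8 | 1-[(7S)-7-(2-iodoethyl)-4,7-dimethylcyclohepta-1,4-dien-1-yl]-2-methylpropan-1-one | CC1=CC[C@@](C)(CCI)C(C(=O)C(C)C)=CC1
F2 | step 8 | (3R,8aR)-6,8a-dimethyl-3-(propan-2-yl)-1,2,3,5,8,8a-hexahydroazulen-3-ol | CC1=CC[C@@]2(C)CC[C@@](O)(C(C)C)C2=CC1
F3 | step 8 | (3R,3aS,4R,8aR)-3a,4-epoxy-6,8a-dimethyl-3-(propan-2-yl)-1,2,3,3a,4,5,8,8a-octahydroazulen-3-ol | CC1=CC[C@@]2(C)CC[C@@](O)(C(C)C)[C@]23O[C@@H]3C1
F4 | step 10 | 1-[(1S,2R,7S)-7-(2-iodoethyl)-4,7-dimethyl-2-(triethylsilyloxy)cyclohept-4-en-1-yl]-2-methylpropan-1-one | CC1=CC[C@@](C)(CCI)[C@H](C(=O)C(C)C)[C@H](O[Si](CC)(CC)CC)C1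
F5 | step 10 | (3R,3aS,4R,8aR)-6,8a-dimethyl-3-(propan-2-yl)-4-(triethylsilyloxy)-1,2,3,3a,4,5,8,8a-octahydroazulen-3-ol | CC1=CC[C@@]2(C)CC[C@@](O)(C(C)C)[C@@H]2[C@H](O[Si](CC)(CC)CC)C1
F6 | step 2 | 3-methyl-3-(prop-2-en-1-yl)oxolan-2-one (racemic) | C=CCC1(C)CCOC1=O
F7 | step 2 | (2S)-2-(2-hydroxyethyl)-2-methyl-N-[(1S)-1-phenylethyl]pent-4-enamide | C=CC[C@@](C)(CCO)C(=O)N[C@@H](C)c1ccccc1
F8 | step 2 | (2R)-2-(2-hydroxyethyl)-2-methyl-N-[(1S)-1-phenylethyl]pent-4-enamide | C=CC[C@](C)(CCO)C(=O)N[C@@H](C)c1ccccc1
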